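**Assumption:** the SMILES decodes to (2R,3S,4S,5R), which is the C2-symmetric, all-trans (2,3-trans, 3,4-trans, 4,5-trans) tetrahydrofuran. I take this structure to be (+)-neoolivil. Lignan numbering is used below: ArC7–C8(C9)–C8'(C9')–C7'Ar.

## Retrosynthetic overview
1. Only one ring is built, the THF. It is closed late by C7–O–C7' cyclodehydration (SN1) of a C2-symmetric 1,4-diaryl-1,4-diol.
2. During ring closure the two CH2OH groups are masked as silyl ethers, so they cannot close to the furofuran (pinoresinol-type) skeleton. One fluoride step removes all silyl groups at the end.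
3. The diol comes from a tetraol, which comes from reductive removal of two Evans auxiliaries.
4. Both C7–C8 bonds and all four stereocentres come from one two-directional Evans syn-aldol of N,N'-succinyl-bis[(R)-4-benzyloxazolidinone] with two O-TBS-vanillin units.
5. The starting materials are vanillin, succinyl chloride and (R)-4-benzyl-2-oxazolidinone.

## Route

**Step 1**
- Reactants: 1, vanillin
- Product: 2, 4-(tert-butyldimethylsilyloxy)-3-methoxybenzaldehyde
- Conditions: TBSCl (1.1 equiv), imidazole, DMF, rt
- Reagents that add atoms: TBSCl, CC(C)(C)[Si](C)(C)Cl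
- Why: Phenol O-silylation masks the acidic OH, keeps the ring electron-rich for the later benzylic ionisation, and is removable without hydrogenolysis, which would endanger the benzylic C–O bonds of the THF.

**Step 2**
- Reactants: 3, (R)-4-benzyl-2-oxazolidinone (2 equiv); 4, succinyl chloride (1 equiv)
- Product: 5, 1,4-bis[(4R)-4-benzyl-2-oxooxazolidin-3-yl]butane-1,4-dione
- Conditions: n-BuLi (2 equiv), THF, −78 °C; then 4, −78 → 0 °C
- Reagents that add atoms: none beyond the reactants (4, O=C(Cl)CCC(=O)Cl, supplies the C9–C8–C8'–C9' unit)
- Why: This is a standard double N-acylation of the lithiated Evans auxiliary by a diacid chloride, and no new stereocentre is formed.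

**Step 3**
- Reactants: 5; 2 (2.4 equiv)
- Product: 6, (2R,3R)-1,4-bis[(4R)-4-benzyl-2-oxooxazolidin-3-yl]-2,3-bis{(R)-hydroxy[4-(TBSO)-3-methoxyphenyl]methyl}butane-1,4-dione
- Conditions: n-Bu2BOTf (2.4 equiv), i-Pr2NEt (2.8 equiv), CH2Cl2, 0 °C; then 2, −78 → 0 °C; pH 7 buffer/MeOH/30% H2O2, 0 °C
- Reagents that add atoms: none beyond the reactants (2 supplies both ArCH(OH) units)
- Why: In this two-directional Evans syn-aldol via the bis-(Z)-boron enolate, each (R)-auxiliary imposes the same Zimmerman–Traxler facial sense (the mirror image of the (S)-auxiliary/PhCHO → 2S,3S outcome), which sets C7, C8, C8' and C7' as R,R,R,R, while the second carbonyl stays masked as an enolate until both additions are complete and so cannot lactonise early.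

**Step 4**
- Reactants: 6
- Product: 7, (1R,2S,3S,4R)-1,4-bis[4-(TBSO)-3-methoxyphenyl]-2,3-bis(hydroxymethyl)butane-1,4-diol
- Conditions: LiBH4 (6 equiv), MeOH (6 equiv), THF/Et2O, 0 °C (auxiliary 3 recovered)
- Reagents that add atoms: none
- Why: Reductive cleavage of the N-acyl oxazolidinones gives the 1,3-diols without touching any stereocentre (the C8 descriptor changes from R to S only through CIP priorities), and any lactonised material is reduced to the same tetraol.

**Step 5**
- Reactants: 7
- Product: 8, (1R,2S,3S,4R)-1,4-bis[4-(TBSO)-3-methoxyphenyl]-2,3-bis[(tert-butyldiphenylsilyloxy)methyl]butane-1,4-diol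
- Conditions: TBDPSCl (2.1 equiv), imidazole, CH2Cl2/DMF, 0 °C
- Reagents that add atoms: TBDPSCl, CC(C)(C)[Si](Cl)(c1ccccc1)c1ccccc1
- Why: Sterically selective silylation takes the two primary alcohols over the hindered secondary benzylic ones, which removes the nucleophiles that would otherwise give 7,9'-ethers or the furofuran.

**Step 6**
- Reactants: 8
- Product: 9, (2R,3S,4S,5R)-2,5-bis[4-(TBSO)-3-methoxyphenyl]-3,4-bis[(TBDPSO)methyl]oxolane
- Conditions: MsCl (1.2 equiv), Et3N (4 equiv), CH2Cl2, −20 → 0 °C
- Reagents that add atoms: none (net loss of H2O)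
- Why: In this SN1 cycloetherification the p-silyloxybenzylic mesylate ionises to a quinonoid cation that the other carbinol oxygen (already correctly configured by the syn-aldol) captures 5-exo, trans to the adjacent CH2OSi group, which gives the kinetically and thermodynamically preferred all-trans THF.

**Step 7**
- Reactants: 9
- Product: 10, (+)-neoolivil
- Conditions: TBAF (5 equiv), AcOH (5 equiv), THF, 0 °C → rt
- Reagents that add atoms: none
- Why: Buffered global fluoride desilylation removes two aryl TBS and two alkyl TBDPS groups in one operation without ionising the benzylic ethers, so no stereocentre is affected.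

## Compound list

| No. | Name | SMILES | Role |
|---|---|---|---|
| 1 | vanillin | `O=Cc1ccc(O)c(OC)c1` | starting material |
| 2 | O-TBS-vanillin | `O=Cc1ccc(O[Si](C)(C)C(C)(C)C)c(OC)c1` | intermediate |
| 3 | (R)-4-benzyl-2-oxazolidinone | `O=C1OC[C@@H](Cc2ccccc2)N1` | starting material |
| 4 | succinyl chloride | `O=C(Cl)CCC(=O)Cl` | starting material |
| 5 | succinyl bis-imide | `O=C(CCC(=O)N1[C@H](Cc2ccccc2)COC1=O)N1[C@H](Cc2ccccc2)COC1=O` | intermediate |
| 6 | bis-syn-aldol adduct | `O[C@@H](c1ccc(O[Si](C)(C)C(C)(C)C)c(OC)c1)[C@H](C(=O)N1[C@H](Cc2ccccc2)COC1=O)[C@@H](C(=O)N1[C@H](Cc2ccccc2)COC1=O)[C@@H](O)c1ccc(O[Si](C)(C)C(C)(C)C)c(OC)c1` | intermediate |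
| 7 | tetraol | `O[C@@H](c1ccc(O[Si](C)(C)C(C)(C)C)c(OC)c1)[C@H](CO)[C@@H](CO)[C@@H](O)c1ccc(O[Si](C)(C)C(C)(C)C)c(OC)c1` | intermediate |
| 8 | 9,9'-bis-TBDPS diol | `O[C@@H](c1ccc(O[Si](C)(C)C(C)(C)C)c(OC)c1)[C@H](CO[Si](c1ccccc1)(c1ccccc1)C(C)(C)C)[C@@H](CO[Si](c1ccccc1)(c1ccccc1)C(C)(C)C)[C@@H](O)c1ccc(O[Si](C)(C)C(C)(C)C)c(OC)c1` | intermediate |
| 9 | tetrasilyl neoolivil | `COc1cc([C@@H]2O[C@@H](c3ccc(O[Si](C)(C)C(C)(C)C)c(OC)c3)[C@H](CO[Si](c3ccccc3)(c3ccccc3)C(C)(C)C)[C@H]2CO[Si](c2ccccc2)(c2ccccc2)C(C)(C)C)ccc1O[Si](C)(C)C(C)(C)C` | intermediate |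
| 10 | (+)-neoolivil | `COc1cc([C@@H]2O[C@@H](c3ccc(O)c(OC)c3)[C@H](CO)[C@H]2CO)ccc1O` | target |

## Summary
- **Total steps:** 7
- **Longest linear sequence:** 6 (steps 2–7 from 3 and 4, or steps 1 and 3–7 from vanillin)

**Three steps most likely to fail, each with a fallback**

1. **Step 3, double aldol.** I know of no direct precedent for the bis-imide case. The mono-imide succinate aldol and two-directional Evans aldols on longer diacid bis-imides are the analogies. The risks are incomplete bis-enolisation, a mismatched second addition, and retro-aldol of the electron-rich adduct.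
   - Fallback: build the backbone by tandem conjugate addition–aldol instead. The lithiated 1,3-dithiane of 2 adds to the appropriate enantiomer of 5-menthyloxy-2(5H)-furanone, anti to the acetal substituent. The enolate is trapped with 2, trans to the new substituent, which gives the correct C8/C8' relationship.
   - Dithiane hydrolysis and LiAlH4 then give the tetraol skeleton. The benzylic epimers are corrected by acid equilibration of the THF to the all-trans isomer.

2. **Step 6, cycloetherification.** The risks are Friedel–Crafts closure to an aryltetralin, E1 loss to a styrene, silyl-ether participation leading to the furofuran, and partial SN2 inversion.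
   - Fallback: change the reactive intermediate. Selectively cleave the two aryl TBS ethers (K2CO3, MeOH), then close the ring through a neutral p-quinone methide by intramolecular oxa-1,6-addition (mild warming or catalytic PPTS) under thermodynamic control. Remove the TBDPS groups last.

3. **Step 4, reductive removal of two hindered imides.** The risks are endocyclic oxazolidinone opening and retro-aldol.
   - Fallback: go through the dilactone. Hydrolyse with LiOOH, then acidify. Both acids lactonise onto the benzylic hydroxyls to give the enantiopure cis-fused exo,exo-2,6-diaryl-3,7-dioxabicyclo[3.3.0]octane-4,8-dione. LiAlH4 then reduces it to tetraol 7, which is the classical dilactone → tetraol reduction.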